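**Plan**

1. Cuts (cembrane numbering, see remark): C7–O of the hydroperoxide (singlet-oxygen ene on C7=C8); lactone O–C3 (carboxylate opening of a 3,4-epoxide); both epoxides (reagent-controlled epoxidation); C7–C8 (Nozaki–Hiyama–Kishi ring closure); C10–C11 (Negishi coupling); C5–C6 (Johnson–Claisen); C3–C4 (Grignard addition).
2. Forward: (R)-limonene oxide is cleaved to a keto aldehyde that already holds C1 and both ring arms. The ketone arm is grown to C8 and the aldehyde arm to C7. The 14-membered carbocycle closes first, then both epoxides go in, the exocyclic allylic alcohol is transposed to the E C7=C8 olefin, C16 is oxidised, the δ-lactone closes, and the ene reaction ends the route.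
3. Enabling feature: the C16 carboxyl sits on C15 and is 1,3 to C3 across C1–C2, so a trans-3,4-epoxide in the 14-membered ring can be opened only 6-exo at C3. The anti pair of lactone oxygen on C3 and tertiary hydroxyl on C4, on an all-equatorial δ-lactone bridged by the macrocycle, is the imprint of that opening.
4. Stereochemistry: C1 from limonene; C3, C4, C11, C12 from Shi epoxidation of E olefins (E from carboalumination and Claisen rearrangement), with C3 inverted in the lactonisation; C15 by equilibration on the lactone; C7 by the substrate-controlled ene reaction.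

Key step: step 15

Remark: cembrane numbering is used (ring C1–C14; C15–C17 the propionate unit on C1 with C16 the carboxyl carbon; C18, C19, C20 the methyls on C4, C8, C12); the target is (1R,3R,4S,7R,11S,12S,15S), and (+)-limonene oxide is taken as the commercial (4R) cis/trans mixture.

**Step 1**
Reactants: 1 (+)-limonene oxide, (4R)-1,2-epoxy-p-menth-8-ene (cis/trans mixture)
Product: 3 (3R)-6-oxo-3-(prop-1-en-2-yl)heptanal, via trans-diol 2 (not isolated)
Conditions: H5IO6 (1.2 equiv), THF/H2O, 0 °C to rt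
Reagents that add atoms: water, O
Why: epoxide hydrolysis followed by periodate glycol cleavage in one flask opens the cyclohexane into a methyl ketone arm (C14–C13–C12) and an aldehyde arm (C2–C3) on the untouched (R) centre, which becomes C1.

**Step 2**
Reactants: 3 (3R)-6-oxo-3-(prop-1-en-2-yl)heptanal
Product: 4 (5R)-7,7-dimethoxy-5-(prop-1-en-2-yl)heptan-2-one
Conditions: HC(OMe)3, MeOH, CeCl3·7H2O (cat.), 0 °C to rt
Reagents that add atoms: trimethyl orthoformate, COC(OC)OC; methanol, CO
Why: chemoselective acetalisation, because the aldehyde forms its acetal far faster than the methyl ketone under cerium catalysis, so only the C3 carbonyl is masked.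

**Step 3**
Reactants: 4 (5R)-7,7-dimethoxy-5-(prop-1-en-2-yl)heptan-2-one
Product: 6 (5R)-7,7-dimethoxy-5-(prop-1-en-2-yl)hept-1-yne, via enol phosphate 5 (not isolated)
Conditions: LDA (1.05 equiv), THF, −78 °C; ClP(O)(OEt)2; then LDA (2.3 equiv), −78 °C to rt; H2O
Reagents that add atoms: none
Why: kinetic enolisation at the methyl group, O-phosphorylation and base-induced elimination of the enol phosphate convert the methyl ketone into the terminal alkyne C12≡C11.

**Step 4**
Reactants: 6 (5R)-7,7-dimethoxy-5-(prop-1-en-2-yl)hept-1-yne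
Product: 8 (1E,5R)-1-iodo-7,7-dimethoxy-2-methyl-5-(prop-1-en-2-yl)hept-1-ene, via alkenylalane 7 (not isolated)
Conditions: Me3Al (3 equiv), Cp2ZrCl2 (0.2 equiv), H2O (1.5 equiv), CH2Cl2, −23 °C; then I2, THF, −23 to 0 °C
Reagents that add atoms: trimethylaluminium, C[Al](C)C; iodine, II
Why: zirconium-catalysed carboalumination adds methyl (C20) and aluminium syn across the alkyne with methyl on the inner carbon, and iodinolysis with retention gives the E alkenyl iodide, which fixes the C11=C12 geometry; the 1,1-disubstituted alkene is inert, and the short low-temperature protocol is chosen to spare the acetal.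

**Step 5**
Reactants: 9 3-bromobut-3-en-1-ol
Product: 10 2-bromo-4-iodobut-1-ene
Conditions: I2, PPh3, imidazole, CH2Cl2, 0 °C
Reagents that add atoms: iodine, II
Why: Appel-type iodination of the primary alcohol gives the alkyl iodide needed for zinc insertion, and the alkenyl bromide is untouched.

**Step 6**
Reactants: 8 (1E,5R)-1-iodo-7,7-dimethoxy-2-methyl-5-(prop-1-en-2-yl)hept-1-ene; 10 2-bromo-4-iodobut-1-ene
Product: 13 (3R,6E)-10-bromo-7-methyl-3-(prop-1-en-2-yl)undeca-6,10-dienal, via organozinc iodide 11 (not isolated), via dimethyl acetal 12 (not isolated)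
Conditions: 10, Zn dust, LiCl, THF, 25 °C; then 8, Pd(PPh3)4 (5 mol%), THF, 25 °C; then 1 M HCl, THF, rt
Reagents that add atoms: water, O
Why: Negishi sp3–sp2 coupling joins C10 to C11 with retention of the E geometry, the alkenyl iodide undergoing oxidative addition much faster than the alkenyl bromide, and the acidic work-up releases the C3 aldehyde.

**Step 7**
Reactants: 13 (3R,6E)-10-bromo-7-methyl-3-(prop-1-en-2-yl)undeca-6,10-dienal
Product: 14 (5R,8E)-12-bromo-2,9-dimethyl-5-(prop-1-en-2-yl)trideca-1,8,12-trien-3-ol (C3 epimers)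
Conditions: CH2=C(CH3)MgBr (1.3 equiv), THF, −78 to −20 °C
Reagents that add atoms: isopropenylmagnesium bromide, CC(=C)[Mg]Br
Why: Grignard addition brings in C4, C18 and C5 as a 2-methylallylic alcohol; the carbinol configuration is irrelevant because it is erased in step 8.

**Step 8**
Reactants: 14 (5R,8E)-12-bromo-2,9-dimethyl-5-(prop-1-en-2-yl)trideca-1,8,12-trien-3-ol
Product: 16 ethyl (4E,7R,10E)-14-bromo-4,11-dimethyl-7-(prop-1-en-2-yl)pentadeca-4,10,14-trienoate, via ketene acetal 15 (not isolated)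
Conditions: CH3C(OEt)3 (8 equiv), EtCO2H (cat.), 138 °C, EtOH distilled off
Reagents that add atoms: triethyl orthoacetate, CCOC(C)(OCC)OCC
Why: Johnson–Claisen rearrangement through a chair transition state with the C2 substituent equatorial forms the C5–C6 bond and the E trisubstituted C3=C4 olefin, and delivers C7 as an ester.

**Step 9**
Reactants: 16 ethyl (4E,7R,10E)-14-bromo-4,11-dimethyl-7-(prop-1-en-2-yl)pentadeca-4,10,14-trienoate
Product: 17 (4E,7R,10E)-14-bromo-4,11-dimethyl-7-(prop-1-en-2-yl)pentadeca-4,10,14-trienal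
Conditions: DIBAL-H (1.1 equiv), CH2Cl2, −78 °C; Rochelle salt
Reagents that add atoms: none
Why: partial reduction of the ester at low temperature stops at the aldehyde because the tetrahedral aluminium hemiacetal survives until work-up.

**Step 10**
Reactants: 17 (4E,7R,10E)-14-bromo-4,11-dimethyl-7-(prop-1-en-2-yl)pentadeca-4,10,14-trienal
Product: 18 (1R,3E,11E)-cembra-3,8(19),11,15-tetraen-7-ol (C7 epimers)
Conditions: CrCl2 (10 equiv), NiCl2 (5 mol%), DMF, 25 to 50 °C, 2 mM, slow addition
Reagents that add atoms: none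
Why: intramolecular Nozaki–Hiyama–Kishi reaction under high dilution closes the 14-membered carbocycle at C7–C8; the C7 configuration is not controlled and is not needed.

**Step 11**
Reactants: 18 (1R,3E,11E)-cembra-3,8(19),11,15-tetraen-7-ol
Product: 19 (1R,3S,4S,11S,12S)-3,4:11,12-diepoxycembra-8(19),15-dien-7-ol (C7 epimers)
Conditions: L-fructose-derived Shi ketone (0.6 equiv), Oxone (2.8 equiv), K2CO3, Bu4NHSO4, borate/EDTA buffer pH 10.5, MeCN/CH2(OMe)2, 0 °C
Reagents that add atoms: potassium peroxymonosulfate (active part of Oxone), [K+].[O-]S(=O)(=O)OO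
Why: Shi asymmetric epoxidation, in which the chiral dioxirane meets each E trisubstituted olefin in the spiro transition state and the L-series ketone should give the S,S epoxide at C3/C4 and at C11/C12; the two 1,1-disubstituted olefins are poor substrates for this dioxirane and should remain.

**Step 12**
Reactants: 19 (1R,3S,4S,11S,12S)-3,4:11,12-diepoxycembra-8(19),15-dien-7-ol
Product: 22 (1R,3S,4S,7E,11S,12S)-3,4:11,12-diepoxycembra-7,15-diene, via sulfonylhydrazine adduct 20 (not isolated), via allylic diazene 21 (not isolated)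
Conditions: 2-O2NC6H4SO2NHNH2, PPh3, DEAD, N-methylmorpholine, −30 °C; then 23 °C
Reagents that add atoms: none
Why: Mitsunobu displacement of the only hydroxyl by the sulfonylhydrazide, loss of sulfinic acid and sigmatropic loss of N2 from the allylic diazene move the double bond to C7=C8 and turn C19 into a methyl group; C6 lies away from C9 in the cyclic transition state, which should give the E olefin from both C7 epimers, and the amine solvent buffers the sulfinic acid so that the epoxides survive.

**Step 13**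
Reactants: 22 (1R,3S,4S,7E,11S,12S)-3,4:11,12-diepoxycembra-7,15-diene
Product: 24 (1R,3S,4S,7E,11S,12S)-3,4:11,12-diepoxycembr-7-en-16-ol (C15 epimers), via alkylborane 23 (not isolated)
Conditions: 9-BBN (1.3 equiv), THF, 0 to 23 °C; then NaOH, H2O2, 0 °C
Reagents that add atoms: hydrogen peroxide, OO
Why: anti-Markovnikov hydroboration–oxidation, in which 9-BBN takes the 1,1-disubstituted isopropenyl group far faster than the trisubstituted ring olefin and leaves epoxides alone; it is placed after step 12 so that step 12 meets a single hydroxyl, and the C15 epimer mixture is corrected in step 15.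

**Step 14**
Reactants: 24 (1R,3S,4S,7E,11S,12S)-3,4:11,12-diepoxycembr-7-en-16-ol
Product: 26 (1R,3S,4S,7E,11S,12S)-3,4:11,12-diepoxycembr-7-en-16-oic acid (C15 epimers), via aldehyde 25 (not isolated)
Conditions: TEMPO (0.2 equiv), PhI(OAc)2 (2.4 equiv), MeCN/pH 7 phosphate buffer, 23 °C
Reagents that add atoms: water, O
Why: oxoammonium oxidation of the primary alcohol through the aldehyde hydrate gives the carboxylic acid under buffered conditions that spare the epoxides and the olefin.

**Step 15**
Reactants: 26 (1R,3S,4S,7E,11S,12S)-3,4:11,12-diepoxycembr-7-en-16-oic acid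
Product: 28 (1R,3R,4S,7E,11S,12S,15S)-11,12-epoxy-4-hydroxycembr-7-en-16,3-olide, via epimeric lactones 27 (not isolated)
Conditions: Cs2CO3 (0.3 equiv), DMF, 60 °C; then KOt-Bu (0.2 equiv), THF, 0 °C; aq. NH4Cl
Reagents that add atoms: none
Why: The carboxylate of the partly neutralised acid, with the remaining free acid hydrogen-bonding to the epoxide oxygen, attacks C3 of the 3,4-epoxide from the rear in an intramolecular SN2 opening; the closest known reaction type is the lactonisation of epoxy carboxylates to hydroxy lactones. The δ-lactone O–C3–C2–C1–C15–C16 closes in the 6-exo-tet mode, whereas attack at the tertiary C4 would be 7-endo and the 11,12-epoxide is out of reach of the tethered carboxylate. C3 is set by inversion of the (3S) epoxide carbon to 3R, and C4 keeps its configuration and emerges as the tertiary alcohol anti to the lactone oxygen. C15 is set by base equilibration of the lactone α-centre towards the epimer with the methyl group equatorial and trans to C14, on a chair whose C1 and C3 ring bonds are both equatorial. The step needs site selectivity between two like trisubstituted epoxides and regioselectivity within one; the 1,3 relation of the C16 carboxyl to C3 through C15–C1–C2 secures the first, and the near-neutral carboxylate conditions, which avoid cationic opening at C4, secure the second.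

**Step 16**
Reactants: 28 (1R,3R,4S,7E,11S,12S,15S)-11,12-epoxy-4-hydroxycembr-7-en-16,3-olide
Product: 29 (1R,3R,4S,7R,11S,12S,15S)-11,12-epoxy-7-hydroperoxy-4-hydroxycembr-8(19)-en-16,3-olide
Conditions: O2, tetraphenylporphyrin (1 mol%), CH2Cl2, visible light, −20 °C; no reductive work-up
Reagents that add atoms: dioxygen, O=O
Why: Schenck ene reaction of singlet oxygen with the only olefin left, in which oxygen bonds to C7 while a C19 hydrogen is taken from the more crowded C6/C19 side of the E olefin, giving the allylic hydroperoxide and the 8(19)-methylene; attack on the outer face of C7=C8 in the lactone-bridged ring is expected to give 7R, and this is the least secure stereocentre of the route.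

**Compound list**

1 | (+)-limonene oxide, (4R)-1,2-epoxy-p-menth-8-ene, cis/trans mixture | CC(=C)[C@@H]1CCC2(C)OC2C1 | starting material
2 | (4R)-p-menth-8-ene-1,2-diol | CC(=C)[C@@H]1CCC(C)(O)C(O)C1 | intermediate
3 | (3R)-6-oxo-3-(prop-1-en-2-yl)heptanal | CC(=O)CC[C@@H](C(C)=C)CC=O | intermediate
4 | (5R)-7,7-dimethoxy-5-(prop-1-en-2-yl)heptan-2-one | CC(=O)CC[C@@H](C(C)=C)CC(OC)OC | intermediate
5 | diethyl (5R)-7,7-dimethoxy-5-(prop-1-en-2-yl)hept-1-en-2-yl phosphate | C=C(OP(=O)(OCC)OCC)CC[C@@H](C(C)=C)CC(OC)OC | intermediate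
6 | (5R)-7,7-dimethoxy-5-(prop-1-en-2-yl)hept-1-yne | C#CCC[C@@H](C(C)=C)CC(OC)OC | intermediate
7 | [(1E,5R)-7,7-dimethoxy-2-methyl-5-(prop-1-en-2-yl)hept-1-en-1-yl]dimethylalane | C[Al](C)/C=C(C)/CC[C@@H](C(C)=C)CC(OC)OC | intermediate
8 | (1E,5R)-1-iodo-7,7-dimethoxy-2-methyl-5-(prop-1-en-2-yl)hept-1-ene | I/C=C(C)/CC[C@@H](C(C)=C)CC(OC)OC | intermediate
9 | 3-bromobut-3-en-1-ol | C=C(Br)CCO | starting material
10 | 2-bromo-4-iodobut-1-ene | C=C(Br)CCI | intermediate
11 | (3-bromobut-3-en-1-yl)zinc iodide | C=C(Br)CC[Zn]I | intermediate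
12 | (5E,9R)-2-bromo-11,11-dimethoxy-6-methyl-9-(prop-1-en-2-yl)undeca-1,5-diene | C=C(Br)CC/C=C(C)/CC[C@@H](C(C)=C)CC(OC)OC | intermediate
13 | (3R,6E)-10-bromo-7-methyl-3-(prop-1-en-2-yl)undeca-6,10-dienal | C=C(Br)CC/C=C(C)/CC[C@@H](C(C)=C)CC=O | intermediate
14 | (5R,8E)-12-bromo-2,9-dimethyl-5-(prop-1-en-2-yl)trideca-1,8,12-trien-3-ol, C3 epimers | C=C(Br)CC/C=C(C)/CC[C@@H](C(C)=C)CC(O)C(C)=C | intermediate
15 | 1-ethoxyvinyl ether of 14 (mixed ketene acetal) | C=C(Br)CC/C=C(C)/CC[C@@H](C(C)=C)CC(OC(=C)OCC)C(C)=C | intermediate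
16 | ethyl (4E,7R,10E)-14-bromo-4,11-dimethyl-7-(prop-1-en-2-yl)pentadeca-4,10,14-trienoate | C=C(Br)CC/C=C(C)/CC[C@@H](C(C)=C)C/C=C(C)/CCC(=O)OCC | intermediate
17 | (4E,7R,10E)-14-bromo-4,11-dimethyl-7-(prop-1-en-2-yl)pentadeca-4,10,14-trienal | C=C(Br)CC/C=C(C)/CC[C@@H](C(C)=C)C/C=C(C)/CCC=O | intermediate
18 | (1R,3E,11E)-cembra-3,8(19),11,15-tetraen-7-ol, C7 epimers | C=C1CC/C=C(C)/CC[C@@H](C(C)=C)C/C=C(C)/CCC1O | intermediate
19 | (1R,3S,4S,11S,12S)-3,4:11,12-diepoxycembra-8(19),15-dien-7-ol, C7 epimers | C=C1CC[C@@H]2O[C@@]2(C)CC[C@@H](C(C)=C)C[C@@H]3O[C@@]3(C)CCC1O | intermediate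
20 | N-[(1R,3S,4S,11S,12S)-3,4:11,12-diepoxycembra-8(19),15-dien-7-yl]-2-nitrobenzenesulfonohydrazide | C=C1CC[C@@H]2O[C@@]2(C)CC[C@@H](C(C)=C)C[C@@H]3O[C@@]3(C)CCC1N(N)S(=O)(=O)c1ccccc1[N+](=O)[O-] | intermediate
21 | (1R,3S,4S,11S,12S)-3,4:11,12-diepoxycembra-8(19),15-dien-7-yldiazene | C=C1CC[C@@H]2O[C@@]2(C)CC[C@@H](C(C)=C)C[C@@H]3O[C@@]3(C)CCC1N=N | intermediate
22 | (1R,3S,4S,7E,11S,12S)-3,4:11,12-diepoxycembra-7,15-diene | C1/C=C(C)/CC[C@@H]2O[C@@]2(C)CC[C@@H](C(C)=C)C[C@@H]3O[C@@]3(C)C1 | intermediate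
23 | 9-[(1R,3S,4S,7E,11S,12S)-3,4:11,12-diepoxycembr-7-en-16-yl]-9-borabicyclo[3.3.1]nonane, C15 epimers | C1/C=C(C)/CC[C@@H]2O[C@@]2(C)CC[C@@H](C(C)CB2C3CCCC2CCC3)C[C@@H]3O[C@@]3(C)C1 | intermediate
24 | (1R,3S,4S,7E,11S,12S)-3,4:11,12-diepoxycembr-7-en-16-ol, C15 epimers | C1/C=C(C)/CC[C@@H]2O[C@@]2(C)CC[C@@H](C(C)CO)C[C@@H]3O[C@@]3(C)C1 | intermediate
25 | (1R,3S,4S,7E,11S,12S)-3,4:11,12-diepoxycembr-7-en-16-al, C15 epimers | C1/C=C(C)/CC[C@@H]2O[C@@]2(C)CC[C@@H](C(C)C=O)C[C@@H]3O[C@@]3(C)C1 | intermediate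
26 | (1R,3S,4S,7E,11S,12S)-3,4:11,12-diepoxycembr-7-en-16-oic acid, C15 epimers | C1/C=C(C)/CC[C@@H]2O[C@@]2(C)CC[C@@H](C(C)C(=O)O)C[C@@H]3O[C@@]3(C)C1 | intermediate
27 | (1R,3R,4S,7E,11S,12S)-11,12-epoxy-4-hydroxycembr-7-en-16,3-olide, C15 epimers | C1/C=C(C)/CC[C@@H]2O[C@@]2(C)CC[C@@H]2C[C@@H](OC(=O)C2C)[C@@](C)(O)C1 | intermediate
28 | (1R,3R,4S,7E,11S,12S,15S)-11,12-epoxy-4-hydroxycembr-7-en-16,3-olide | C1/C=C(C)/CC[C@@H]2O[C@@]2(C)CC[C@@H]2C[C@@H](OC(=O)[C@H]2C)[C@@](C)(O)C1 | intermediate
29 | (1R,3R,4S,7R,11S,12S,15S)-11,12-epoxy-7-hydroperoxy-4-hydroxycembr-8(19)-en-16,3-olide | C=C1CC[C@@H]2O[C@@]2(C)CC[C@@H]2C[C@@H](OC(=O)[C@H]2C)[C@@](C)(O)CC[C@H]1OO | target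

**Totals**

Total steps: 16. Longest linear sequence: 15 (steps 1–4 and 6–16).

**Steps most likely to fail**

1. Step 16. What may go wrong: hydrogen abstraction from the C6 methylene in place of the C19 methyl, and attack of singlet oxygen on both faces of the olefin. Fallback, which sets C7 by reagent control: from 28 the photo-oxygenation is run and the crude hydroperoxides are reduced with PPh3 to the C7-epimeric 7-hydroxy-8(19)-ene lactones F1. The tertiary C8 alcohols of the other regiochemistry are removed at this point. Dess–Martin oxidation gives the 8(19)-en-7-one F2, and catecholborane with (R)-2-methyl-CBS-oxazaborolidine should give the 7S alcohol F3. MsCl/Et3N at −30 °C gives the 7S methanesulfonate F4. Displacement with 2-methoxyprop-2-yl hydroperoxide and CsOH in DMF should proceed with inversion to the 7R perketal F5, and aqueous AcOH unmasks the hydroperoxide, which rejoins the route at 29.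

2. Step 11. What may go wrong: competing epoxidation of the two 1,1-disubstituted olefins, and loss of reagent control because the ring conformation shields one olefin face. Fallback, which epoxidises before ring closure: from 16 the same Shi epoxidation is run on the open chain, where there is no ring bias and the bromoalkene is electron-poor, to give the bis-epoxy ester F6. DIBAL-H at −78 °C gives the bis-epoxy aldehyde F7, and the Nozaki–Hiyama–Kishi ring closure of F7 comes back to the route at 19.

3. Step 12. What may go wrong: Mitsunobu displacement at the C19 terminus of the allyl system (SN2′), which would give the deoxygenated exocyclic olefin, and partial formation of the Z olefin. Fallback, which enters the same diazene from a carbonyl: from 19 Dess–Martin oxidation gives the 3,4:11,12-diepoxycembra-8(19),15-dien-7-one F8, and TsNHNH2 gives its tosylhydrazone F9. Catecholborane followed by NaOAc adds hydride to the C=N carbon, so only the C7 diazene can form, and the product rejoins the route at 22.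

**Further compounds**

F1 | step 16 | (1R,3R,4S,11S,12S,15S)-11,12-epoxy-4,7-dihydroxycembr-8(19)-en-16,3-olide, C7 epimers | C=C1CC[C@@H]2O[C@@]2(C)CC[C@@H]2C[C@@H](OC(=O)[C@H]2C)[C@@](C)(O)CCC1O
F2 | step 16 | (1R,3R,4S,11S,12S,15S)-11,12-epoxy-4-hydroxy-7-oxocembr-8(19)-en-16,3-olide | C=C1CC[C@@H]2O[C@@]2(C)CC[C@@H]2C[C@@H](OC(=O)[C@H]2C)[C@@](C)(O)CCC1=O
F3 | step 16 | (1R,3R,4S,7S,11S,12S,15S)-11,12-epoxy-4,7-dihydroxycembr-8(19)-en-16,3-olide | C=C1CC[C@@H]2O[C@@]2(C)CC[C@@H]2C[C@@H](OC(=O)[C@H]2C)[C@@](C)(O)CC[C@@H]1O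
F4 | step 16 | 7S methanesulfonate of F3 | C=C1CC[C@@H]2O[C@@]2(C)CC[C@@H]2C[C@@H](OC(=O)[C@H]2C)[C@@](C)(O)CC[C@@H]1OS(C)(=O)=O
F5 | step 16 | (7R)-7-(2-methoxyprop-2-ylperoxy) analogue of 29 | C=C1CC[C@@H]2O[C@@]2(C)CC[C@@H]2C[C@@H](OC(=O)[C@H]2C)[C@@](C)(O)CC[C@H]1OOC(C)(C)OC
F6 | step 11 | ethyl (4S,5S,7R,10S,11S)-14-bromo-4,5:10,11-diepoxy-4,11-dimethyl-7-(prop-1-en-2-yl)pentadec-14-enoate | C=C(Br)CC[C@@H]1O[C@@]1(C)CC[C@@H](C(C)=C)C[C@@H]1O[C@@]1(C)CCC(=O)OCC
F7 | step 11 | (4S,5S,7R,10S,11S)-14-bromo-4,5:10,11-diepoxy-4,11-dimethyl-7-(prop-1-en-2-yl)pentadec-14-enal | C=C(Br)CC[C@@H]1O[C@@]1(C)CC[C@@H](C(C)=C)C[C@@H]1O[C@@]1(C)CCC=O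
F8 | step 12 | (1R,3S,4S,11S,12S)-3,4:11,12-diepoxycembra-8(19),15-dien-7-one | C=C1CC[C@@H]2O[C@@]2(C)CC[C@@H](C(C)=C)C[C@@H]3O[C@@]3(C)CCC1=O
F9 | step 12 | 4-methylbenzenesulfonylhydrazone of F8 | C=C1CC[C@@H]2O[C@@]2(C)CC[C@@H](C(C)=C)C[C@@H]3O[C@@]3(C)CCC1=NNS(=O)(=O)c1ccc(C)cc1
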